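**Retrosynthetic overview**

1. Target 17 ⇒ (−)-β-pinene 11 + isobutylidene syncarpic acid 16 (from syncarpic acid 14 and isovaleraldehyde 15) by an oxa-Diels–Alder disconnection of O1'–C2' and C3'–C4'; the dihydropyran ring is formed last and carries the spiro centre and C4'.
2. 11 ⇒ (+)-nopinone 10 (methylenation); 14 ⇒ 2,4,6-trihydroxyacetophenone 12 (dearomatizing tetramethylation, then deacetylation).
3. 10 ⇒ bornane hydroxy tosylate 8: the pinane six-membered ring that runs through the CMe2 carbon (C1–C2–C3–C4–C5–C6) is never closed at its final size. It grows by one atom out of the bornane five-membered ring C1–C6–C5–C4–C7 when C7 (the CMe2 carbon) shifts from C1 to C2 (semipinacol); the cyclobutane appears in the same event by contraction of the ring C1–C2–C3–C4–C7.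
4. Feature that makes this possible: in 8 the endo C2–OTs bond is antiperiplanar to the C1–C7 bond (and gauche to C1–C6), and the bridgehead C1 carries a hydroxyl whose alkoxide pushes the shift and ends as the C=O of 10; the bridgehead C4 of the chiral pool is kept and fixes the new bridgehead.
5. 8 ⇒ diol 7 ⇒ ketol 6 ⇒ (1R)-(−)-ketopinic acid 2 ⇒ (1R)-(−)-10-camphorsulfonyl chloride 1. Order of ring formation: syncarpic ring (step 7) and bornane (bought) → pinane six-membered ring and cyclobutane (step 5) → dihydropyran (step 9).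

Key step: step 5

Remark on the chemistry: the β-triketones 13, 14 and 16 are written as one tautomer each; they react through their enol or enone forms. Bornane locants (C1 bridgehead with oxygen, C2, C3, C4 bridgehead with H, C5, C6, C7 = CMe2) are used for 1–9, pinane locants for 10, 11 and 17.

**Step 1**
Reactants: 1 (1R)-(−)-10-camphorsulfonyl chloride
Product: 2 (1R,4S)-7,7-dimethyl-2-oxobicyclo[2.2.1]heptane-1-carboxylic acid ((1R)-(−)-ketopinic acid)
Conditions: KMnO4, Na2CO3, H2O, 90 °C; then aq. H2SO4
Reagents that add atoms: potassium permanganate [K+].[O-][Mn](=O)(=O)=O; water O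
Why: Permanganate oxidation of a camphorsulfonyl chloride (through the sulfene) to the bridgehead carboxylic acid is a standard preparation of ketopinic acid and leaves the ketone and both stereocentres untouched.

**Step 2**
Reactants: 2 (1R)-(−)-ketopinic acid
Product: 6 (1R,4S)-1-hydroxy-7,7-dimethylbicyclo[2.2.1]heptan-2-one, via ketopinoyl chloride 3 (not isolated), via Barton ester 4 (not isolated), via bridgehead hydroperoxide 5 (not isolated)
Conditions: (COCl)2, DMF (cat.), CH2Cl2, 0 °C → rt; sodium 2-thioxopyridin-1(2H)-olate, DMAP (cat.), PhMe, dark, rt; O2, t-BuSH, hν (tungsten lamp), 10 °C; PPh3, rt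
Reagents that add atoms: oxygen O=O
Why: Barton decarboxylation with trapping of the bridgehead radical by O2 (decarboxylative hydroxylation) needs no bridgehead cation and tolerates the ketone, and no stereocentre is made because the bridgehead configuration is fixed by the bicycle.

**Step 3**
Reactants: 6 (1R,4S)-1-hydroxy-7,7-dimethylbicyclo[2.2.1]heptan-2-one
Product: 7 (1R,2R,4S)-7,7-dimethylbicyclo[2.2.1]heptane-1,2-diol (2-hydroxyl endo)
Conditions: Li, NH3(l)/THF, −78 °C; NH4Cl
Reagents that add atoms: none
Why: Dissolving-metal reduction through the ketyl should give the more stable endo alcohol (as camphor gives borneol, whereas hydride reagents attack the endo face and would give the exo alcohol), so C2 (R) is set under thermodynamic control; the C1–O bond lies in the nodal plane of the ketyl and should not be cleaved, and any exo epimer is removed by chromatography.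

**Step 4**
Reactants: 7 (1R,2R,4S)-7,7-dimethylbicyclo[2.2.1]heptane-1,2-diol
Product: 8 (1R,2R,4S)-1-hydroxy-7,7-dimethylbicyclo[2.2.1]heptan-2-yl 4-methylbenzenesulfonate
Conditions: TsCl, pyridine, DMAP (cat.), CH2Cl2, 0 °C → rt
Reagents that add atoms: 4-methylbenzenesulfonyl chloride Cc1ccc(S(=O)(=O)Cl)cc1
Why: Selective O-sulfonylation of the secondary alcohol (the tertiary bridgehead hydroxyl is too hindered to react) forms only an O–S bond, so C2 keeps its endo configuration.

**Step 5**
Reactants: 8 (1R,2R,4S)-1-hydroxy-7,7-dimethylbicyclo[2.2.1]heptan-2-yl 4-methylbenzenesulfonate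
Product: 10 (1R,5S)-6,6-dimethylbicyclo[3.1.1]heptan-2-one ((+)-nopinone), via potassium alkoxide 9 (not isolated)
Conditions: KOt-Bu (1.1 equiv), THF, 0 → 40 °C
Reagents that add atoms: none
Why: Deprotonation of the bridgehead hydroxyl gives alkoxide 9, whose oxygen lone pair pushes the C1–C7 σ-bond into the backside of the endo C2–OTs bond in a concerted 1,2-shift that expels tosylate and leaves C1 as the ketone carbon. This is a base-induced semipinacol rearrangement of a 2-sulfonyloxy alcohol, the reaction type used to convert bicyclo[2.2.2]octan-1-ols into bicyclo[3.2.1]octanones, and anionic 1,2-shifts of this kind are known to build cyclobutanes against strain (semibenzilic contractions). The six-membered ring through the CMe2 carbon is not closed by cyclization but arises by one-atom ring expansion of the bornane five-membered ring C1–C6–C5–C4–C7, into which C2 is inserted, while the cyclobutane arises by contraction of the five-membered ring C1–C2–C3–C4–C7, from which C1 is expelled. The one stereocentre that is made, the new pinane bridgehead (old C2), forms with inversion because C7 enters from the exo face, and its configuration is dictated by the untouched bridgehead C4, since the CMe2 bridge must span both carbons on the same side. The step needs migration of C7 and not of C6 (which would give 3,3-dimethylnorbornan-2-one) and must outrun elimination: the endo C2–O bond is antiperiplanar only to C1–C7, the non-ionizing basic medium avoids a free C2 cation that C6 would capture, and no β-hydrogen is antiperiplanar to the endo tosylate. Formation of the C=O bond from the alkoxide with loss of tosylate should outweigh the extra strain of the bicyclo[3.1.1]heptane.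

**Step 6**
Reactants: 10 (+)-nopinone
Product: 11 (1S,5S)-6,6-dimethyl-2-methylidenebicyclo[3.1.1]heptane ((−)-β-pinene)
Conditions: Ph3PCH3Br, KOt-Bu, THF, rt → reflux
Reagents that add atoms: methyltriphenylphosphonium bromide C[P+](c1ccccc1)(c1ccccc1)c1ccccc1.[Br-]
Why: Wittig methylenation of a ketone, known for nopinone itself, leaves the stereocentres untouched because C1 is a bridgehead that cannot epimerize.

**Step 7**
Reactants: 12 2,4,6-trihydroxyacetophenone
Product: 13 2-acetyl-3-hydroxy-4,4,6,6-tetramethylcyclohex-2-ene-1,5-dione (acetylsyncarpic acid)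
Conditions: MeI (5 equiv), NaOMe, MeOH, reflux; then aq. HCl
Reagents that add atoms: iodomethane CI
Why: Exhaustive C-methylation of the acylphloroglucinol anion dearomatizes the ring to the gem-dimethylated acyl trione, the known entry to syncarpic acids; no stereocentre is formed.

**Step 8**
Reactants: 13 acetylsyncarpic acid
Product: 14 2,2,4,4-tetramethylcyclohexane-1,3,5-trione (syncarpic acid)
Conditions: 6 M HCl (aq.), reflux
Reagents that add atoms: none
Why: Acid-mediated retro-Claisen deacetylation of the β-triketone gives the parent trione; no stereocentre is formed.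

**Step 9**
Reactants: 11 (−)-β-pinene; 14 syncarpic acid; 15 isovaleraldehyde (3-methylbutanal)
Product: 17 (1R,2R,4'R,5S)-6,6,6',6',8',8'-hexamethyl-4'-(2-methylpropyl)-3',4'-dihydrospiro[bicyclo[3.1.1]heptane-2,2'-chromene]-5',7'(6'H,8'H)-dione (target), via isobutylidene syncarpic acid 16 (not isolated)
Conditions: ethylenediammonium diacetate (10 mol%), PhMe, rt → 80 °C, sealed tube, 11 in excess (3 equiv)
Reagents that add atoms: none
Why: Domino Knoevenagel condensation and inverse-electron-demand oxa-Diels–Alder reaction, the reaction type used for syncarpic acid–terpene adducts, joins the CH2 terminus of the alkene to the alkylidene carbon and the enone oxygen to C2; the spiro centre is set by attack on the alkene face anti to the gem-dimethyl bridge, and C4' by the orientation of the oxadiene with the bridgehead C1 beneath it, an orientation not expected to be strongly preferred, so the 4'-epimer should accompany 17 and is to be removed by chromatography.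

**Compound list**

1 | (1R)-(−)-10-camphorsulfonyl chloride, [(1R,4S)-7,7-dimethyl-2-oxobicyclo[2.2.1]heptan-1-yl]methanesulfonyl chloride | CC1(C)[C@H]2CC[C@]1(CS(=O)(=O)Cl)C(=O)C2 | starting material
2 | (1R)-(−)-ketopinic acid, (1R,4S)-7,7-dimethyl-2-oxobicyclo[2.2.1]heptane-1-carboxylic acid | CC1(C)[C@H]2CC[C@]1(C(=O)O)C(=O)C2 | intermediate
3 | ketopinoyl chloride, (1R,4S)-7,7-dimethyl-2-oxobicyclo[2.2.1]heptane-1-carbonyl chloride | CC1(C)[C@H]2CC[C@]1(C(=O)Cl)C(=O)C2 | intermediate
4 | Barton ester, 2-thioxopyridin-1(2H)-yl (1R,4S)-7,7-dimethyl-2-oxobicyclo[2.2.1]heptane-1-carboxylate | CC1(C)[C@H]2CC[C@]1(C(=O)ON1C=CC=CC1=S)C(=O)C2 | intermediate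
5 | bridgehead hydroperoxide, (1R,4S)-1-hydroperoxy-7,7-dimethylbicyclo[2.2.1]heptan-2-one | CC1(C)[C@H]2CC[C@]1(OO)C(=O)C2 | intermediate
6 | (1R,4S)-1-hydroxy-7,7-dimethylbicyclo[2.2.1]heptan-2-one | CC1(C)[C@H]2CC[C@]1(O)C(=O)C2 | intermediate
7 | (1R,2R,4S)-7,7-dimethylbicyclo[2.2.1]heptane-1,2-diol (2-OH endo) | CC1(C)[C@H]2CC[C@]1(O)[C@H](O)C2 | intermediate
8 | (1R,2R,4S)-1-hydroxy-7,7-dimethylbicyclo[2.2.1]heptan-2-yl 4-methylbenzenesulfonate (tosylate endo) | CC1(C)[C@H]2CC[C@]1(O)[C@H](OS(=O)(=O)c1ccc(C)cc1)C2 | intermediate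
9 | potassium (1R,2R,4S)-7,7-dimethyl-2-(tosyloxy)bicyclo[2.2.1]heptan-1-olate | CC1(C)[C@H]2CC[C@]1([O-])[C@H](OS(=O)(=O)c1ccc(C)cc1)C2.[K+] | intermediate
10 | (+)-nopinone, (1R,5S)-6,6-dimethylbicyclo[3.1.1]heptan-2-one | CC1(C)[C@H]2CCC(=O)[C@@H]1C2 | intermediate
11 | (−)-β-pinene, (1S,5S)-6,6-dimethyl-2-methylidenebicyclo[3.1.1]heptane | CC1(C)[C@H]2CCC(=C)[C@@H]1C2 | intermediate
12 | 2,4,6-trihydroxyacetophenone | CC(=O)c1c(O)cc(O)cc1O | starting material
13 | acetylsyncarpic acid, 2-acetyl-3-hydroxy-4,4,6,6-tetramethylcyclohex-2-ene-1,5-dione | CC(=O)C1=C(O)C(C)(C)C(=O)C(C)(C)C1=O | intermediate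
14 | syncarpic acid, 2,2,4,4-tetramethylcyclohexane-1,3,5-trione | CC1(C)C(=O)CC(=O)C(C)(C)C1=O | intermediate
15 | isovaleraldehyde, 3-methylbutanal | CC(C)CC=O | starting material
16 | isobutylidene syncarpic acid, 2,2,4,4-tetramethyl-6-(3-methylbutylidene)cyclohexane-1,3,5-trione | CC(C)CC=C1C(=O)C(C)(C)C(=O)C(C)(C)C1=O | intermediate
17 | (1R,2R,4'R,5S)-6,6,6',6',8',8'-hexamethyl-4'-(2-methylpropyl)-3',4'-dihydrospiro[bicyclo[3.1.1]heptane-2,2'-chromene]-5',7'(6'H,8'H)-dione | CC(C)C[C@@H]1C[C@@]2(CC[C@H]3C[C@@H]2C3(C)C)OC2=C1C(=O)C(C)(C)C(=O)C2(C)C | target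

**Step count and risks**

Total step count: 9 steps. Longest linear sequence: 7 steps (steps 1–6 and 9); the syncarpic acid branch (steps 7 and 8) joins at step 9.

The three steps most likely to fail:

Step 5 (key step). The 1,2-shift must pass a strained transition state. If it is slow, transfer of the sulfonyl group to the bridgehead oxygen may take over; if ionization sets in, capture of a C2 cation by C6 (giving a norbornanone) may take over. The fallback keeps the same C7 shift but changes the nucleofuge and the medium (deaminative, Tiffeneau–Demjanov-type semipinacol). It sets out from 6, which is condensed with hydroxylamine (NH2OH·HCl, NaOAc, EtOH) to (1R,4S)-1-hydroxy-7,7-dimethylbicyclo[2.2.1]heptan-2-one oxime F1. Dissolving-metal reduction (Na, n-PrOH, reflux) should give the endo amine, (1R,2R,4S)-2-amino-7,7-dimethylbicyclo[2.2.1]heptan-1-ol F2, as camphor oxime gives bornylamine. Diazotization (NaNO2, aq. AcOH, 0 °C) gives (1R,2R,4S)-1-hydroxy-7,7-dimethylbicyclo[2.2.1]heptane-2-diazonium acetate F3, which should lose N2 with migration of the antiperiplanar C7 and come back to the route at 10. This path also no longer depends on steps 3 and 4.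

Step 9. The two orientations of the oxadiene over the alkene may be poorly discriminated (4'-epimers), and an ene reaction of β-pinene may compete. The fallback sets the two centres in separate events and sets out from 10 and 13.
- The dianion of 13 (LDA, 2.2 equiv, THF, −78 °C) should add to the ketone of 10 from the face anti to the gem-dimethyl bridge to give the aldol 3-hydroxy-2-{[(1R,2S,5S)-2-hydroxy-6,6-dimethylbicyclo[3.1.1]heptan-2-yl]acetyl}-4,4,6,6-tetramethylcyclohex-2-ene-1,5-dione F4.
- Pyrrolidine/AcOH in PhMe at 50 °C (E1cB dehydration, then oxa-Michael closure by attack of the enol oxygen on C2 anti to the gem-dimethyl bridge, Kabbe-type) should give the spiro-pyranone (1R,2R,5S)-6,6,6',6',8',8'-hexamethylspiro[bicyclo[3.1.1]heptane-2,2'-chromene]-4',5',7'(3'H,6'H,8'H)-trione F5.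
- KHMDS and PhNTf2 (THF, −78 °C) give the enol triflate (1R,2S,5S)-6,6,6',6',8',8'-hexamethyl-5',7'-dioxo-5',6',7',8'-tetrahydrospiro[bicyclo[3.1.1]heptane-2,2'-chromen]-4'-yl trifluoromethanesulfonate F6.
- Negishi coupling with isobutylzinc bromide (Pd(PPh3)4, THF, rt) gives the 2H-pyran (1R,2R,5S)-6,6,6',6',8',8'-hexamethyl-4'-(2-methylpropyl)spiro[bicyclo[3.1.1]heptane-2,2'-chromene]-5',7'(6'H,8'H)-dione F7.
- Hydrogenation at room temperature (H2, Rh/Al2O3, EtOAc), run at once so that electrocyclic ring opening cannot erode the spiro centre, should deliver hydrogen to the face flanked by the C3 methylene, away from the bridgehead C1 and its CMe2 bridge. This places the isobutyl group on the C1 side and comes back to the route at 17.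

Step 3. Protonation of the ketyl may show poor facial selectivity, so that the exo alcohol forms alongside the endo alcohol. The fallback makes the endo C2–O bond by addition to an alkene instead of reduction of the ketone, and sets out from 6. Condensation with tosylhydrazide (TsNHNH2, MeOH) gives N'-[(1R,4S)-1-hydroxy-7,7-dimethylbicyclo[2.2.1]heptan-2-ylidene]-4-methylbenzenesulfonohydrazide F8. A Shapiro reaction (MeLi, 3.3 equiv, Et2O/THF, 0 °C → rt) gives the bridgehead allylic alcohol (1S,4S)-7,7-dimethylbicyclo[2.2.1]hept-2-en-1-ol F9. Hydroboration–oxidation (BH3·THF; then NaOH, H2O2) should place boron on C2, the carbon next to the allylic oxygen, from the endo face, because the exo face is shielded by the syn methyl of C7. This comes back to the route at 7.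

**Further compounds**

F1 | step 5 | (1R,4S)-1-hydroxy-7,7-dimethylbicyclo[2.2.1]heptan-2-one oxime | CC1(C)[C@H]2CC[C@]1(O)C(=NO)C2
F2 | step 5 | (1R,2R,4S)-2-amino-7,7-dimethylbicyclo[2.2.1]heptan-1-ol (amino group endo) | CC1(C)[C@H]2CC[C@]1(O)[C@H](N)C2
F3 | step 5 | (1R,2R,4S)-1-hydroxy-7,7-dimethylbicyclo[2.2.1]heptane-2-diazonium acetate | CC1(C)[C@H]2CC[C@]1(O)[C@H]([N+]#N)C2.CC(=O)[O-]
F4 | step 9 | 3-hydroxy-2-{[(1R,2S,5S)-2-hydroxy-6,6-dimethylbicyclo[3.1.1]heptan-2-yl]acetyl}-4,4,6,6-tetramethylcyclohex-2-ene-1,5-dione | O=C(C[C@@]1(O)CC[C@H]2C[C@@H]1C2(C)C)C1=C(O)C(C)(C)C(=O)C(C)(C)C1=O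
F5 | step 9 | (1R,2R,5S)-6,6,6',6',8',8'-hexamethylspiro[bicyclo[3.1.1]heptane-2,2'-chromene]-4',5',7'(3'H,6'H,8'H)-trione | O=C1C[C@@]2(CC[C@H]3C[C@@H]2C3(C)C)OC2=C1C(=O)C(C)(C)C(=O)C2(C)C
F6 | step 9 | (1R,2S,5S)-6,6,6',6',8',8'-hexamethyl-5',7'-dioxo-5',6',7',8'-tetrahydrospiro[bicyclo[3.1.1]heptane-2,2'-chromen]-4'-yl trifluoromethanesulfonate | FC(F)(F)S(=O)(=O)OC1=C[C@@]2(CC[C@H]3C[C@@H]2C3(C)C)OC2=C1C(=O)C(C)(C)C(=O)C2(C)C
F7 | step 9 | (1R,2R,5S)-6,6,6',6',8',8'-hexamethyl-4'-(2-methylpropyl)spiro[bicyclo[3.1.1]heptane-2,2'-chromene]-5',7'(6'H,8'H)-dione | CC(C)CC1=C[C@@]2(CC[C@H]3C[C@@H]2C3(C)C)OC2=C1C(=O)C(C)(C)C(=O)C2(C)C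
F8 | step 3 | N'-[(1R,4S)-1-hydroxy-7,7-dimethylbicyclo[2.2.1]heptan-2-ylidene]-4-methylbenzenesulfonohydrazide | CC1(C)[C@H]2CC[C@]1(O)C(=NNS(=O)(=O)c1ccc(C)cc1)C2
F9 | step 3 | (1S,4S)-7,7-dimethylbicyclo[2.2.1]hept-2-en-1-ol | CC1(C)[C@H]2CC[C@]1(O)C=C2
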